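**Retrosynthetic overview**
1. Target 32 ⇒ 8β-hydroxy lactone 25 + (E)-4-silyloxy-2-methylbut-2-enoic acid 30 (late esterification, final desilylation).
2. The ten-membered carbocycle and the trans-fused γ-lactone are formed together by making the C6–C7 bond: a new catalytic macrocyclising allylboration/lactonisation of aldehyde–allylboronate 22 (sets C6 and C7).
3. Allylboronate 20 (C8 cis to the ester) ⇐ ynoate 18 by cis-hydroalumination/borylmethylation; 18 ⇐ α-silyloxy ester 13.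
4. C9–C10 bond: the (Z)-alkenyl Grignard from iodide 7 opens methyl (R)-glycidate 8 (C8 from the chiral pool); 7 ⇐ aldehyde 6 by Stork–Zhao olefination (sets 1(10)Z).
5. 6 ⇐ nerol 1: Sharpless epoxidation (cis-oxirane, C4 and C5), PMB ether, ozonolysis. Ring order: oxirane first, then carbocycle and lactone in one step.

Assumption: the SMILES is taken literally, i.e. (4R,5S,6S,7R,8R) with a cis 4α,5α-epoxide, a 1(10)Z alkene, a trans-fused 12,6α-lactone (H-6β, H-7α) and an 8β-ester; germacrane locants C1–C15 are used throughout.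

**Route**

Step 1
Reactants: 1 nerol
Product: 2 (2S,3R)-2,3-epoxynerol
Conditions: Ti(OiPr)4 (5 mol%), L-(+)-diethyl tartrate (6 mol%), t-BuOOH, 4 Å MS, CH2Cl2, −20 °C
Reagents that add atoms: tert-butyl hydroperoxide, CC(C)(C)OO
Why: Sharpless asymmetric epoxidation of the (Z)-allylic alcohol; the L-(+)-tartrate complex delivers oxygen to the face that gives the (2S,3R) cis-oxirane (C5 and C4 of the target), and the remote alkene lacks the directing hydroxyl and is untouched.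

Step 2
Reactants: 2 (2S,3R)-2,3-epoxynerol
Product: 4 (2S,3R)-2-{[(4-methoxybenzyl)oxy]methyl}-3-methyl-3-(4-methylpent-3-en-1-yl)oxirane, via sodium alkoxide 3 (not isolated)
Conditions: NaH, DMF/THF, 0 °C; then PMBCl, Bu4NI (cat.), 0 °C → rt
Reagents that add atoms: 4-methoxybenzyl chloride, COc1ccc(CCl)cc1
Why: Williamson ether synthesis on the primary alkoxide; fast alkylation in cold aprotic medium suppresses Payne rearrangement and no stereocentre is touched.

Step 3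
Reactants: 4 (2S,3R)-2-{[(4-methoxybenzyl)oxy]methyl}-3-methyl-3-(4-methylpent-3-en-1-yl)oxirane
Product: 6 3-[(2R,3S)-3-{[(4-methoxybenzyl)oxy]methyl}-2-methyloxiran-2-yl]propanal, via secondary ozonide 5 (not isolated)
Conditions: O3, CH2Cl2, −78 °C (stopped at first blue colour); then PPh3, −78 °C → rt
Reagents that add atoms: ozone, [O-][O+]=O
Why: Ozonolysis of the electron-rich trisubstituted alkene is far faster than attack on the anisyl ring, and reductive cleavage of the ozonide with PPh3 gives the aldehyde while the oxirane and ether are inert.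

Step 4
Reactants: 6 3-[(2R,3S)-3-{[(4-methoxybenzyl)oxy]methyl}-2-methyloxiran-2-yl]propanal
Product: 7 (2S,3R)-3-[(3Z)-4-iodopent-3-en-1-yl]-2-{[(4-methoxybenzyl)oxy]methyl}-3-methyloxirane
Conditions: EtPPh3I, n-BuLi, THF, rt; [I][I], −78 °C; NaN(SiMe3)2, −20 °C; then 6, −78 °C
Reagents that add atoms: ethyltriphenylphosphonium iodide, CC[P+](c1ccccc1)(c1ccccc1)c1ccccc1.[I-]; iodine, [I][I]
Why: Stork–Zhao Wittig olefination with the α-iodo ylide gives the (Z)-2-iodoalk-2-ene under kinetic control (iodine cis to the chain), which fixes the later 1(10)Z geometry.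

Step 5
Reactants: 7 (2S,3R)-3-[(3Z)-4-iodopent-3-en-1-yl]-2-{[(4-methoxybenzyl)oxy]methyl}-3-methyloxirane; 8 methyl (R)-glycidate
Product: 12 methyl (2R,4Z)-2-hydroxy-7-[(2R,3S)-3-{[(4-methoxybenzyl)oxy]methyl}-2-methyloxiran-2-yl]-4-methylhept-4-enoate, via alkenyllithium 9 (not isolated), via alkenylmagnesium bromide 10 (not isolated), via bromomagnesium alkoxide 11 (not isolated)
Conditions: t-BuLi (2 equiv), Et2O, −78 °C; MgBr2·OEt2; CuI (10 mol%), 8, THF, −40 °C; H2O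
Reagents that add atoms: none
Why: Iodine–lithium exchange and transmetalation retain the alkene geometry, and the copper-catalysed SN2 epoxide opening occurs at the unsubstituted glycidate carbon (C9), so the C8 stereocentre (R) comes unchanged from the chiral pool.

Step 6
Reactants: 12 methyl (2R,4Z)-2-hydroxy-7-[(2R,3S)-3-{[(4-methoxybenzyl)oxy]methyl}-2-methyloxiran-2-yl]-4-methylhept-4-enoate
Product: 13 methyl (2R,4Z)-2-[(tert-butyldimethylsilyl)oxy]-7-[(2R,3S)-3-{[(4-methoxybenzyl)oxy]methyl}-2-methyloxiran-2-yl]-4-methylhept-4-enoate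
Conditions: TBSCl, imidazole, DMF, rt
Reagents that add atoms: tert-butyldimethylsilyl chloride, CC(C)(C)[Si](C)(C)Cl
Why: Standard silyl ether formation on the secondary alcohol under mildly basic conditions that spare the oxirane and the ester.

Step 7
Reactants: 13 methyl (2R,4Z)-2-[(tert-butyldimethylsilyl)oxy]-7-[(2R,3S)-3-{[(4-methoxybenzyl)oxy]methyl}-2-methyloxiran-2-yl]-4-methylhept-4-enoate
Product: 15 (2R,4Z)-2-[(tert-butyldimethylsilyl)oxy]-7-[(2R,3S)-3-{[(4-methoxybenzyl)oxy]methyl}-2-methyloxiran-2-yl]-4-methylhept-4-enal, via aluminium hemiacetal 14 (not isolated)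
Conditions: i-Bu2AlH, CH2Cl2, −78 °C; aq. potassium sodium tartrate
Reagents that add atoms: none
Why: Partial ester reduction: the α-silyloxy ester stops at the chelated aluminium hemiacetal at −78 °C and releases the aldehyde on work-up without epimerising C8.

Step 8
Reactants: 15 (2R,4Z)-2-[(tert-butyldimethylsilyl)oxy]-7-[(2R,3S)-3-{[(4-methoxybenzyl)oxy]methyl}-2-methyloxiran-2-yl]-4-methylhept-4-enal
Product: 16 (2S,3R)-3-[(3Z,6R)-8,8-dibromo-6-[(tert-butyldimethylsilyl)oxy]-4-methylocta-3,7-dien-1-yl]-2-{[(4-methoxybenzyl)oxy]methyl}-3-methyloxirane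
Conditions: CBr4, PPh3, Et3N, CH2Cl2, 0 °C
Reagents that add atoms: carbon tetrabromide, BrC(Br)(Br)Br
Why: Corey–Fuchs dibromo-olefination (a Wittig-type reaction) under amine-buffered conditions that protect the oxirane and silyl ether.

Step 9
Reactants: 16 (2S,3R)-3-[(3Z,6R)-8,8-dibromo-6-[(tert-butyldimethylsilyl)oxy]-4-methylocta-3,7-dien-1-yl]-2-{[(4-methoxybenzyl)oxy]methyl}-3-methyloxirane
Product: 18 methyl (4R,6Z)-4-[(tert-butyldimethylsilyl)oxy]-9-[(2R,3S)-3-{[(4-methoxybenzyl)oxy]methyl}-2-methyloxiran-2-yl]-6-methylnon-6-en-2-ynoate, via lithium acetylide 17 (not isolated)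
Conditions: n-BuLi (2.1 equiv), THF, −78 °C; then ClCO2Me, −78 → 0 °C
Reagents that add atoms: methyl chloroformate, COC(=O)Cl
Why: Second stage of the Corey–Fuchs alkyne synthesis (bromine–lithium exchange and Fritsch–Buttenberg–Wiechell rearrangement) gives the lithium acetylide, which is C-acylated by the chloroformate.

Step 10
Reactants: 18 methyl (4R,6Z)-4-[(tert-butyldimethylsilyl)oxy]-9-[(2R,3S)-3-{[(4-methoxybenzyl)oxy]methyl}-2-methyloxiran-2-yl]-6-methylnon-6-en-2-ynoate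
Product: 20 methyl (2Z,4R,6Z)-4-[(tert-butyldimethylsilyl)oxy]-9-[(2R,3S)-3-{[(4-methoxybenzyl)oxy]methyl}-2-methyloxiran-2-yl]-6-methyl-2-[(4,4,5,5-tetramethyl-1,3,2-dioxaborolan-2-yl)methyl]nona-2,6-dienoate, via α-alumino enoate 19 (not isolated)
Conditions: i-Bu2AlH, HMPA, MeCu (10 mol%), THF, −30 °C; then ICH2Bpin, −30 °C → rt
Reagents that add atoms: 2-(iodomethyl)-4,4,5,5-tetramethyl-1,3,2-dioxaborolane, ICB1OC(C)(C)C(C)(C)O1
Why: Copper-catalysed conjugate cis-hydroalumination of the ynoate puts H and Al cis, and C-alkylation with the iodomethylboronate proceeds with retention, so C8 ends cis to CO2Me and trans to CH2B, the geometry needed for a trans lactone.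

Step 11
Reactants: 20 methyl (2Z,4R,6Z)-4-[(tert-butyldimethylsilyl)oxy]-9-[(2R,3S)-3-{[(4-methoxybenzyl)oxy]methyl}-2-methyloxiran-2-yl]-6-methyl-2-[(4,4,5,5-tetramethyl-1,3,2-dioxaborolan-2-yl)methyl]nona-2,6-dienoate
Product: 21 methyl (2Z,4R,6Z)-4-[(tert-butyldimethylsilyl)oxy]-9-[(2R,3S)-3-(hydroxymethyl)-2-methyloxiran-2-yl]-6-methyl-2-[(4,4,5,5-tetramethyl-1,3,2-dioxaborolan-2-yl)methyl]nona-2,6-dienoate
Conditions: DDQ, CH2Cl2/pH 7 buffer, 0 °C
Reagents that add atoms: none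
Why: Oxidative PMB ether cleavage by DDQ (single-electron transfer from the anisyl ring) is neutral, and the electron-poor ester-substituted allylboronate, silyl ether and oxirane are not oxidised.

Step 12
Reactants: 21 methyl (2Z,4R,6Z)-4-[(tert-butyldimethylsilyl)oxy]-9-[(2R,3S)-3-(hydroxymethyl)-2-methyloxiran-2-yl]-6-methyl-2-[(4,4,5,5-tetramethyl-1,3,2-dioxaborolan-2-yl)methyl]nona-2,6-dienoate
Product: 22 methyl (2Z,4R,6Z)-4-[(tert-butyldimethylsilyl)oxy]-9-[(2R,3R)-3-formyl-2-methyloxiran-2-yl]-6-methyl-2-[(4,4,5,5-tetramethyl-1,3,2-dioxaborolan-2-yl)methyl]nona-2,6-dienoate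
Conditions: Dess–Martin periodinane, NaHCO3, CH2Cl2, 0 °C → rt; used at once
Reagents that add atoms: none
Why: Buffered Dess–Martin oxidation gives the α,β-epoxy aldehyde without epimerisation, and the 2-alkoxycarbonyl allylboronate is too unreactive to add to it without an acid catalyst.

Step 13
Reactants: 22 methyl (2Z,4R,6Z)-4-[(tert-butyldimethylsilyl)oxy]-9-[(2R,3R)-3-formyl-2-methyloxiran-2-yl]-6-methyl-2-[(4,4,5,5-tetramethyl-1,3,2-dioxaborolan-2-yl)methyl]nona-2,6-dienoate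
Product: 24 8β-[(tert-butyldimethylsilyl)oxy]-4α,5α-epoxy-(1(10)Z)-germacra-1(10),11(13)-dien-12,6α-olide, via macrocyclic pinacol borate 23 (not isolated)
Conditions: (S)-TRIP (10 mol%), 4 Å MS, toluene (2 mM), −20 °C → rt; then 45 °C
Reagents that add atoms: none
Why: Proposed new method: a chiral-phosphoric-acid-catalysed macrocyclising allylboration with in situ lactonisation, in which the acid hydrogen-bonds to a pinacol oxygen and to the formyl group and so switches on a closed six-membered chair transition state for the otherwise sluggish ester-substituted allylboronate only at high dilution inside the catalyst pocket; the enoate geometry (C8 trans to CH2B) puts both tether ends equatorial and gives the 6,7-anti (trans-lactone) relationship, the catalyst enantiomer and the Cornforth preference of the α,β-epoxy aldehyde both direct attack to the Si face of C6 (5,6-anti, 6S), the C8–H eclipses the enoate plane (A(1,3) control) with C9 anti to the forming bond, and the resulting borate acylates onto the methyl ester; the closest known reactions are the phosphoric-acid-catalysed intermolecular allylboration of aldehydes and the tandem allylboration–lactonisation of 2-alkoxycarbonyl allylboronates, neither yet shown for closing a ten-membered carbocycle.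

Step 14
Reactants: 24 8β-[(tert-butyldimethylsilyl)oxy]-4α,5α-epoxy-(1(10)Z)-germacra-1(10),11(13)-dien-12,6α-olide
Product: 25 8β-hydroxy-4α,5α-epoxy-(1(10)Z)-germacra-1(10),11(13)-dien-12,6α-olide
Conditions: HF·pyridine, pyridine, THF, 0 °C → rt
Reagents that add atoms: none
Why: Fluoride-driven desilylation buffered with pyridine removes the secondary silyl ether and leaves the oxirane, the α-methylene lactone and the alkene intact.

Step 15
Reactants: 26 (tert-butyldimethylsilyloxy)acetaldehyde; 27 ethyl 2-(triphenylphosphoranylidene)propanoate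
Product: 28 ethyl (2E)-4-[(tert-butyldimethylsilyl)oxy]-2-methylbut-2-enoate
Conditions: CH2Cl2, rt
Reagents that add atoms: none
Why: Wittig olefination with a stabilised α-methyl ylide gives the (E)-trisubstituted enoate (ester trans to the CH2O group).

Step 16
Reactants: 28 ethyl (2E)-4-[(tert-butyldimethylsilyl)oxy]-2-methylbut-2-enoate
Product: 30 (2E)-4-[(tert-butyldimethylsilyl)oxy]-2-methylbut-2-enoic acid, via lithium carboxylate 29 (not isolated)
Conditions: LiOH, THF/H2O, 0 °C → rt; then aq. HCl to pH 4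
Reagents that add atoms: lithium hydroxide, [Li+].[OH-]
Why: Ester saponification; the primary silyl ether survives LiOH and a brief mild acidification, and the alkene geometry is not affected.

Step 17
Reactants: 25 8β-hydroxy-4α,5α-epoxy-(1(10)Z)-germacra-1(10),11(13)-dien-12,6α-olide; 30 (2E)-4-[(tert-butyldimethylsilyl)oxy]-2-methylbut-2-enoic acid
Product: 31 8β-{[(2E)-4-[(tert-butyldimethylsilyl)oxy]-2-methylbut-2-enoyl]oxy}-4α,5α-epoxy-(1(10)Z)-germacra-1(10),11(13)-dien-12,6α-olide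
Conditions: DCC, DMAP (cat.), CH2Cl2, 0 °C → rt
Reagents that add atoms: none
Why: Steglich esterification acylates the 8β-hydroxyl with retention at C8 because the C8–O bond is not broken.

Step 18
Reactants: 31 8β-{[(2E)-4-[(tert-butyldimethylsilyl)oxy]-2-methylbut-2-enoyl]oxy}-4α,5α-epoxy-(1(10)Z)-germacra-1(10),11(13)-dien-12,6α-olide
Product: 32 8β-{[(2E)-4-hydroxy-2-methylbut-2-enoyl]oxy}-4α,5α-epoxy-(1(10)Z)-germacra-1(10),11(13)-dien-12,6α-olide
Conditions: HF·pyridine, pyridine, THF, 0 °C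
Reagents that add atoms: none
Why: Buffered fluoride desilylation removes the primary allylic silyl ether without touching the two esters, the oxirane or the exocyclic enoate.

**Compound list**
1 | nerol, (2Z)-3,7-dimethylocta-2,6-dien-1-ol | CC(C)=CCC/C(C)=C\CO | starting material
2 | [(2S,3R)-3-methyl-3-(4-methylpent-3-en-1-yl)oxiran-2-yl]methanol ((2S,3R)-2,3-epoxynerol) | CC(C)=CCC[C@@]1(C)O[C@H]1CO | intermediate
3 | sodium alkoxide of 2 | CC(C)=CCC[C@@]1(C)O[C@H]1C[O-].[Na+] | intermediate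
4 | (2S,3R)-2-{[(4-methoxybenzyl)oxy]methyl}-3-methyl-3-(4-methylpent-3-en-1-yl)oxirane | CC(C)=CCC[C@@]1(C)O[C@H]1COCc1ccc(OC)cc1 | intermediate
5 | secondary ozonide of 4: 3,3-dimethyl-5-{2-[(2R,3S)-3-{[(4-methoxybenzyl)oxy]methyl}-2-methyloxiran-2-yl]ethyl}-1,2,4-trioxolane (both epimers at the trioxolane CH) | CC1(C)OOC(CC[C@@]2(C)O[C@H]2COCc2ccc(OC)cc2)O1 | intermediate
6 | 3-[(2R,3S)-3-{[(4-methoxybenzyl)oxy]methyl}-2-methyloxiran-2-yl]propanal | O=CCC[C@@]1(C)O[C@H]1COCc1ccc(OC)cc1 | intermediate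
7 | (2S,3R)-3-[(3Z)-4-iodopent-3-en-1-yl]-2-{[(4-methoxybenzyl)oxy]methyl}-3-methyloxirane | I/C(C)=C\CC[C@@]1(C)O[C@H]1COCc1ccc(OC)cc1 | intermediate
8 | methyl (2R)-oxirane-2-carboxylate (methyl (R)-glycidate) | COC(=O)[C@H]1CO1 | starting material
9 | (Z)-alkenyllithium from 7 (Li in place of I) | [Li]/C(C)=C\CC[C@@]1(C)O[C@H]1COCc1ccc(OC)cc1 | intermediate
10 | (Z)-alkenylmagnesium bromide from 9 | Br[Mg]/C(C)=C\CC[C@@]1(C)O[C@H]1COCc1ccc(OC)cc1 | intermediate
11 | bromomagnesium alkoxide of 12 | COC(=O)[C@H](O[Mg]Br)C/C(C)=C\CC[C@@]1(C)O[C@H]1COCc1ccc(OC)cc1 | intermediate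
12 | methyl (2R,4Z)-2-hydroxy-7-[(2R,3S)-3-{[(4-methoxybenzyl)oxy]methyl}-2-methyloxiran-2-yl]-4-methylhept-4-enoate | COC(=O)[C@H](O)C/C(C)=C\CC[C@@]1(C)O[C@H]1COCc1ccc(OC)cc1 | intermediate
13 | methyl (2R,4Z)-2-[(tert-butyldimethylsilyl)oxy]-7-[(2R,3S)-3-{[(4-methoxybenzyl)oxy]methyl}-2-methyloxiran-2-yl]-4-methylhept-4-enoate | COC(=O)[C@H](O[Si](C)(C)C(C)(C)C)C/C(C)=C\CC[C@@]1(C)O[C@H]1COCc1ccc(OC)cc1 | intermediate
14 | diisobutylaluminium hemiacetal of 13 (O–Al and OMe on the former ester carbon) | COC(O[Al](CC(C)C)CC(C)C)[C@H](O[Si](C)(C)C(C)(C)C)C/C(C)=C\CC[C@@]1(C)O[C@H]1COCc1ccc(OC)cc1 | intermediate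
15 | (2R,4Z)-2-[(tert-butyldimethylsilyl)oxy]-7-[(2R,3S)-3-{[(4-methoxybenzyl)oxy]methyl}-2-methyloxiran-2-yl]-4-methylhept-4-enal | O=C[C@H](O[Si](C)(C)C(C)(C)C)C/C(C)=C\CC[C@@]1(C)O[C@H]1COCc1ccc(OC)cc1 | intermediate
16 | (2S,3R)-3-[(3Z,6R)-8,8-dibromo-6-[(tert-butyldimethylsilyl)oxy]-4-methylocta-3,7-dien-1-yl]-2-{[(4-methoxybenzyl)oxy]methyl}-3-methyloxirane | BrC(Br)=C[C@H](O[Si](C)(C)C(C)(C)C)C/C(C)=C\CC[C@@]1(C)O[C@H]1COCc1ccc(OC)cc1 | intermediate
17 | lithium acetylide from 16 (terminal alkyne carbon lithiated) | [Li]C#C[C@H](O[Si](C)(C)C(C)(C)C)C/C(C)=C\CC[C@@]1(C)O[C@H]1COCc1ccc(OC)cc1 | intermediate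
18 | methyl (4R,6Z)-4-[(tert-butyldimethylsilyl)oxy]-9-[(2R,3S)-3-{[(4-methoxybenzyl)oxy]methyl}-2-methyloxiran-2-yl]-6-methylnon-6-en-2-ynoate | COC(=O)C#C[C@H](O[Si](C)(C)C(C)(C)C)C/C(C)=C\CC[C@@]1(C)O[C@H]1COCc1ccc(OC)cc1 | intermediate
19 | α-(diisobutylalumino) enoate from 18 (H and Al cis; C8 cis to CO2Me) | COC(=O)/C([Al](CC(C)C)CC(C)C)=C\[C@H](O[Si](C)(C)C(C)(C)C)C/C(C)=C\CC[C@@]1(C)O[C@H]1COCc1ccc(OC)cc1 | intermediate
20 | methyl (2Z,4R,6Z)-4-[(tert-butyldimethylsilyl)oxy]-9-[(2R,3S)-3-{[(4-methoxybenzyl)oxy]methyl}-2-methyloxiran-2-yl]-6-methyl-2-[(4,4,5,5-tetramethyl-1,3,2-dioxaborolan-2-yl)methyl]nona-2,6-dienoate | COC(=O)/C(CB1OC(C)(C)C(C)(C)O1)=C\[C@H](O[Si](C)(C)C(C)(C)C)C/C(C)=C\CC[C@@]1(C)O[C@H]1COCc1ccc(OC)cc1 | intermediate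
21 | methyl (2Z,4R,6Z)-4-[(tert-butyldimethylsilyl)oxy]-9-[(2R,3S)-3-(hydroxymethyl)-2-methyloxiran-2-yl]-6-methyl-2-[(4,4,5,5-tetramethyl-1,3,2-dioxaborolan-2-yl)methyl]nona-2,6-dienoate | COC(=O)/C(CB1OC(C)(C)C(C)(C)O1)=C\[C@H](O[Si](C)(C)C(C)(C)C)C/C(C)=C\CC[C@@]1(C)O[C@H]1CO | intermediate
22 | methyl (2Z,4R,6Z)-4-[(tert-butyldimethylsilyl)oxy]-9-[(2R,3R)-3-formyl-2-methyloxiran-2-yl]-6-methyl-2-[(4,4,5,5-tetramethyl-1,3,2-dioxaborolan-2-yl)methyl]nona-2,6-dienoate | COC(=O)/C(CB1OC(C)(C)C(C)(C)O1)=C\[C@H](O[Si](C)(C)C(C)(C)C)C/C(C)=C\CC[C@@]1(C)O[C@H]1C=O | intermediate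
23 | methyl 8β-[(tert-butyldimethylsilyl)oxy]-4α,5α-epoxy-6α-[(4,4,5,5-tetramethyl-1,3,2-dioxaborolan-2-yl)oxy]-(1(10)Z)-germacra-1(10),11(13)-dien-12-oate (H-7α) | C=C(C(=O)OC)[C@@H]1[C@H](O[Si](C)(C)C(C)(C)C)C/C(C)=C\CC[C@@]2(C)O[C@H]2[C@H]1OB1OC(C)(C)C(C)(C)O1 | intermediate
24 | 8β-[(tert-butyldimethylsilyl)oxy]-4α,5α-epoxy-(1(10)Z)-germacra-1(10),11(13)-dien-12,6α-olide (H-6β, H-7α) | C=C1C(=O)O[C@H]2[C@H]1[C@H](O[Si](C)(C)C(C)(C)C)C/C(C)=C\CC[C@@]1(C)O[C@@H]21 | intermediate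
25 | 8β-hydroxy-4α,5α-epoxy-(1(10)Z)-germacra-1(10),11(13)-dien-12,6α-olide | C=C1C(=O)O[C@H]2[C@H]1[C@H](O)C/C(C)=C\CC[C@@]1(C)O[C@@H]21 | intermediate
26 | (tert-butyldimethylsilyloxy)acetaldehyde | CC(C)(C)[Si](C)(C)OCC=O | starting material
27 | ethyl 2-(triphenylphosphoranylidene)propanoate | CCOC(=O)C(C)=P(c1ccccc1)(c1ccccc1)c1ccccc1 | starting material
28 | ethyl (2E)-4-[(tert-butyldimethylsilyl)oxy]-2-methylbut-2-enoate | CCOC(=O)/C(C)=C/CO[Si](C)(C)C(C)(C)C | intermediate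
29 | lithium (2E)-4-[(tert-butyldimethylsilyl)oxy]-2-methylbut-2-enoate | [Li+].[O-]C(=O)/C(C)=C/CO[Si](C)(C)C(C)(C)C | intermediate
30 | (2E)-4-[(tert-butyldimethylsilyl)oxy]-2-methylbut-2-enoic acid | OC(=O)/C(C)=C/CO[Si](C)(C)C(C)(C)C | intermediate
31 | 8β-{[(2E)-4-[(tert-butyldimethylsilyl)oxy]-2-methylbut-2-enoyl]oxy}-4α,5α-epoxy-(1(10)Z)-germacra-1(10),11(13)-dien-12,6α-olide | C=C1C(=O)O[C@H]2[C@H]1[C@H](OC(=O)/C(C)=C/CO[Si](C)(C)C(C)(C)C)C/C(C)=C\CC[C@@]1(C)O[C@@H]21 | intermediate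
32 | 8β-{[(2E)-4-hydroxy-2-methylbut-2-enoyl]oxy}-4α,5α-epoxy-(1(10)Z)-germacra-1(10),11(13)-dien-12,6α-olide, (4R,5S,6S,7R,8R) | C=C1C(=O)O[C@H]2[C@H]1[C@H](OC(=O)/C(C)=C/CO)C/C(C)=C\CC[C@@]1(C)O[C@@H]21 | target

**Step count**
Total: 18 steps. Longest linear sequence: 16 steps (steps 1–14, 17 and 18, from nerol 1); steps 15–16 make the side-chain acid 30.

**Three steps most likely to fail**

Step 13 (proposed new step). The ten-membered closure may be slow, or the C8 centre may be mismatched with the catalyst and the epoxy aldehyde bias. The fallback uses known chemistry, sets out from 20 and comes back at 24. Oxidation of the C–B bond of 20 with NaBO3·4H2O gives the allylic alcohol methyl (2Z,4R,6Z)-2-(hydroxymethyl)-4-silyloxy-nona-2,6-dienoate F5. CBr4/PPh3 converts it into the allylic bromide F6. DDQ removes the PMB group to give the primary alcohol F7, and Dess–Martin oxidation gives the bromo aldehyde F8. A Nozaki–Hiyama allylation with CrCl2 in THF/DMF at high dilution, the established ring closure of 2-(bromomethyl)acrylates onto aldehydes for germacranolides, gives the macrocyclic hydroxy ester F9. F9 lactonises with catalytic pyridinium p-toluenesulfonate to 24; diastereomers are separated at this stage.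

Step 10. The hydroalumination may reduce the oxirane or give poor trapping with the iodomethylboronate. The fallback sets out from 18 and comes back at 20. Syn-hydrostannation with Bu3SnH and Pd(PPh3)4 gives the α-stannyl enoate F3 (tin next to the ester, H and Sn cis). Iododestannylation with iodine gives the α-iodo enoate F4 with retention. Negishi coupling of F4 with IZnCH2Bpin and Pd(PPh3)4 gives 20 with the same alkene geometry.

Step 4. The Stork–Zhao olefination can give a modest yield and Z/E ratio. The fallback sets out from 6 and comes back at 9. Dibromo-olefination of 6 (CBr4, PPh3, Et3N) gives the 1,1-dibromoalkene F1. Trans-selective mono-methylation with MeZnCl and PdCl2(DPEphos) replaces only the bromine trans to the chain and gives the (Z)-2-bromoalkene F2. Bromine–lithium exchange on F2 with t-BuLi gives alkenyllithium 9, which continues as in step 5.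

Further compounds
F1 | step 4 | (2S,3R)-3-(4,4-dibromobut-3-en-1-yl)-2-{[(4-methoxybenzyl)oxy]methyl}-3-methyloxirane | BrC(Br)=CCC[C@@]1(C)O[C@H]1COCc1ccc(OC)cc1
F2 | step 4 | (2S,3R)-3-[(3Z)-4-bromopent-3-en-1-yl]-2-{[(4-methoxybenzyl)oxy]methyl}-3-methyloxirane | Br/C(C)=C\CC[C@@]1(C)O[C@H]1COCc1ccc(OC)cc1
F3 | step 10 | methyl (2E,4R,6Z)-4-[(tert-butyldimethylsilyl)oxy]-9-[(2R,3S)-3-{[(4-methoxybenzyl)oxy]methyl}-2-methyloxiran-2-yl]-6-methyl-2-(tributylstannyl)nona-2,6-dienoate | COC(=O)/C([Sn](CCCC)(CCCC)CCCC)=C\[C@H](O[Si](C)(C)C(C)(C)C)C/C(C)=C\CC[C@@]1(C)O[C@H]1COCc1ccc(OC)cc1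
F4 | step 10 | methyl (2E,4R,6Z)-4-[(tert-butyldimethylsilyl)oxy]-2-iodo-9-[(2R,3S)-3-{[(4-methoxybenzyl)oxy]methyl}-2-methyloxiran-2-yl]-6-methylnona-2,6-dienoate | COC(=O)/C(I)=C\[C@H](O[Si](C)(C)C(C)(C)C)C/C(C)=C\CC[C@@]1(C)O[C@H]1COCc1ccc(OC)cc1
F5 | step 13 | methyl (2Z,4R,6Z)-4-[(tert-butyldimethylsilyl)oxy]-2-(hydroxymethyl)-9-[(2R,3S)-3-{[(4-methoxybenzyl)oxy]methyl}-2-methyloxiran-2-yl]-6-methylnona-2,6-dienoate | COC(=O)/C(CO)=C\[C@H](O[Si](C)(C)C(C)(C)C)C/C(C)=C\CC[C@@]1(C)O[C@H]1COCc1ccc(OC)cc1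
F6 | step 13 | methyl (2E,4R,6Z)-2-(bromomethyl)-4-[(tert-butyldimethylsilyl)oxy]-9-[(2R,3S)-3-{[(4-methoxybenzyl)oxy]methyl}-2-methyloxiran-2-yl]-6-methylnona-2,6-dienoate | COC(=O)/C(CBr)=C\[C@H](O[Si](C)(C)C(C)(C)C)C/C(C)=C\CC[C@@]1(C)O[C@H]1COCc1ccc(OC)cc1
F7 | step 13 | methyl (2E,4R,6Z)-2-(bromomethyl)-4-[(tert-butyldimethylsilyl)oxy]-9-[(2R,3S)-3-(hydroxymethyl)-2-methyloxiran-2-yl]-6-methylnona-2,6-dienoate | COC(=O)/C(CBr)=C\[C@H](O[Si](C)(C)C(C)(C)C)C/C(C)=C\CC[C@@]1(C)O[C@H]1CO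
F8 | step 13 | methyl (2E,4R,6Z)-2-(bromomethyl)-4-[(tert-butyldimethylsilyl)oxy]-9-[(2R,3R)-3-formyl-2-methyloxiran-2-yl]-6-methylnona-2,6-dienoate | COC(=O)/C(CBr)=C\[C@H](O[Si](C)(C)C(C)(C)C)C/C(C)=C\CC[C@@]1(C)O[C@H]1C=O
F9 | step 13 | methyl 8β-[(tert-butyldimethylsilyl)oxy]-4α,5α-epoxy-6α-hydroxy-(1(10)Z)-germacra-1(10),11(13)-dien-12-oate | C=C(C(=O)OC)[C@@H]1[C@H](O[Si](C)(C)C(C)(C)C)C/C(C)=C\CC[C@@]2(C)O[C@H]2[C@H]1O
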